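**Retrosynthetic overview**
- Feature used: the oxane ring (O, C1–C5) of this 1,5-epoxy diarylheptanoid has C5 bonded to the ring oxygen and to C6, which is one carbon from the ring B benzylic C7; with C7 as a ketone, O–C5=C6–C7=O is a β-alkoxy enone that can accept a C4 radical at C5.
- Endgame: the target comes from the C7 ketone by reduction, dehydration to the C6=C7 styrene, desilylation, and a final hydrogenation that also removes the three benzyl ethers.
- Key disconnection: the C4–C5 ring bond, made by 6-exo radical cyclisation of a C4 iodide onto the (E)-β-alkoxy enone; the oxane is the only ring formed in the route (rings A and B are bought), and C5 is set cis to C1 and C3.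
- Tether: O–C5 by phosphine-catalysed addition of the C1 carbinol to the ring B aryl ethynyl ketone, then chloride-to-iodide exchange.
- C1 is set by oxazaborolidine-catalysed borane reduction of the ring A aryl ketone, itself made from the ring A aryllithium and the Weinreb amide of silylated ethyl (S)-4-chloro-3-hydroxybutanoate (C3 from the chiral pool).

Key step: step 11

Remark: the chain is numbered C1 (benzylic carbon on ring A, the 3,4-dioxygenated 5-methoxyphenyl ring) to C7 (benzylic carbon on ring B); the target is taken as the all-cis oxane with C1 S, C3 R, C5 S, and the CIP letters at C3 and C5 change along the route only because substituent ranking changes, not the spatial arrangement.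

Step 1
Reactants: 1 ethyl (3S)-4-chloro-3-hydroxybutanoate
Product: 2 ethyl (3S)-3-[(tert-butyldimethylsilyl)oxy]-4-chlorobutanoate
Conditions: TBSCl, imidazole, DMF, rt
Reagents that add atoms: tert-butyldimethylsilyl chloride, CC(C)(C)[Si](C)(C)Cl
Why: Standard silylation of the secondary alcohol protects the future C3 oxygen (configuration untouched) before the organometallic steps and prevents epoxide formation from the chlorohydrin.

Step 2
Reactants: 2 ethyl (3S)-3-[(tert-butyldimethylsilyl)oxy]-4-chlorobutanoate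
Product: 3 (3S)-3-[(tert-butyldimethylsilyl)oxy]-4-chloro-N-methoxy-N-methylbutanamide
Conditions: MeNH(OMe)·HCl, iPrMgCl, THF, −20 to 0 °C
Reagents that add atoms: N,O-dimethylhydroxylamine hydrochloride, CNOC.Cl
Why: Aminolysis of the ethyl ester by the magnesium amide of N,O-dimethylhydroxylamine (Weinreb amide formation) is mild enough at low temperature to leave the β-silyloxy group and the primary chloride in place.

Step 3
Reactants: 4 5-bromo-2-hydroxy-3-methoxybenzaldehyde
Product: 6 5-bromo-3-methoxybenzene-1,2-diol, via aryl formate 5 (not isolated)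
Conditions: H2O2 (30% aq), NaOH, H2O/THF, 0 °C to rt, N2; then HCl
Reagents that add atoms: hydrogen peroxide, OO
Why: Dakin oxidation of an ortho-hydroxybenzaldehyde (hydroperoxide addition, aryl migration to oxygen, hydrolysis of the formate) replaces the formyl group by hydroxyl and so gives the ring A oxygenation pattern with bromine para to the central oxygen.

Step 4
Reactants: 6 5-bromo-3-methoxybenzene-1,2-diol
Product: 7 1,2-bis(benzyloxy)-5-bromo-3-methoxybenzene
Conditions: BnBr, K2CO3, DMF, 60 °C, N2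
Reagents that add atoms: benzyl bromide, BrCc1ccccc1
Why: Williamson etherification of both phenols gives benzyl ethers that tolerate aryllithium, borane, stannane and fluoride chemistry and are removed in the final hydrogenation.

Step 5
Reactants: 7 1,2-bis(benzyloxy)-5-bromo-3-methoxybenzene; 3 (3S)-3-[(tert-butyldimethylsilyl)oxy]-4-chloro-N-methoxy-N-methylbutanamide
Product: 10 (3S)-1-[3,4-bis(benzyloxy)-5-methoxyphenyl]-3-[(tert-butyldimethylsilyl)oxy]-4-chlorobutan-1-one, via aryllithium 8 (not isolated), via lithium hemiaminal adduct 9 (not isolated)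
Conditions: n-BuLi, THF, −78 °C; then 3, −78 to −40 °C; aq NH4Cl
Reagents that add atoms: none
Why: Bromine–lithium exchange followed by acylation of the aryllithium with the Weinreb amide should stop at the ketone because the chelated tetrahedral adduct persists until work-up, and the primary chloride is inert to the aryllithium at low temperature.

Step 6
Reactants: 10 (3S)-1-[3,4-bis(benzyloxy)-5-methoxyphenyl]-3-[(tert-butyldimethylsilyl)oxy]-4-chlorobutan-1-one
Product: 11 (1S,3S)-1-[3,4-bis(benzyloxy)-5-methoxyphenyl]-3-[(tert-butyldimethylsilyl)oxy]-4-chlorobutan-1-ol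
Conditions: (R)-Me-CBS [(3aR)-1-methyl-3,3-diphenyltetrahydro-1H,3H-pyrrolo[1,2-c][1,3,2]oxazaborole] (0.2 equiv), BH3·SMe2, THF, −20 °C; MeOH
Reagents that add atoms: none
Why: In the Corey–Bakshi–Shibata reduction of an aryl alkyl ketone the aryl group takes the large-substituent position, so the (R)-catalyst should give the (1S)-carbinol under reagent control (the sense of acetophenone to (S)-1-phenylethanol), which is the 1,3-anti relationship to the C3 silyl ether that the all-cis ring needs.

Step 7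
Reactants: 12 4-(benzyloxy)-3-methoxybenzaldehyde
Product: 13 1-[4-(benzyloxy)-3-methoxyphenyl]prop-2-yn-1-ol (racemic)
Conditions: HC≡CMgBr, THF, 0 °C; aq NH4Cl
Reagents that add atoms: ethynylmagnesium bromide, C#C[Mg]Br
Why: 1,2-Addition of an alkynyl Grignard reagent to an aromatic aldehyde gives the propargylic alcohol, whose stereocentre is immaterial because it is oxidised in the next step.

Step 8
Reactants: 13 1-[4-(benzyloxy)-3-methoxyphenyl]prop-2-yn-1-ol
Product: 14 1-[4-(benzyloxy)-3-methoxyphenyl]prop-2-yn-1-one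
Conditions: MnO2 (activated), CH2Cl2, rt
Reagents that add atoms: none
Why: Activated MnO2 selectively oxidises the benzylic propargylic alcohol to the terminal aryl ynone under neutral conditions that neither hydrate nor polymerise the alkyne.

Step 9
Reactants: 11 (1S,3S)-1-[3,4-bis(benzyloxy)-5-methoxyphenyl]-3-[(tert-butyldimethylsilyl)oxy]-4-chlorobutan-1-ol; 14 1-[4-(benzyloxy)-3-methoxyphenyl]prop-2-yn-1-one
Product: 15 (2E)-1-[4-(benzyloxy)-3-methoxyphenyl]-3-{(1S,3S)-1-[3,4-bis(benzyloxy)-5-methoxyphenyl]-3-[(tert-butyldimethylsilyl)oxy]-4-chlorobutoxy}prop-2-en-1-one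
Conditions: PMe3 (0.2 equiv), CH2Cl2, 0 °C to rt, slow addition of 14
Reagents that add atoms: none
Why: Phosphine-catalysed oxa-Michael addition of the C1 alcohol to the terminal ynone (the phosphine adds first, the zwitterion deprotonates the alcohol, the alkoxide adds and PMe3 is expelled) should give the (E)-β-alkoxy enone without touching the C1–O bond, so C1 keeps its configuration, and the sluggish primary chloride does not alkylate the transient alkoxide.

Step 10
Reactants: 15 (2E)-1-[4-(benzyloxy)-3-methoxyphenyl]-3-{(1S,3S)-1-[3,4-bis(benzyloxy)-5-methoxyphenyl]-3-[(tert-butyldimethylsilyl)oxy]-4-chlorobutoxy}prop-2-en-1-one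
Product: 16 (2E)-1-[4-(benzyloxy)-3-methoxyphenyl]-3-{(1S,3S)-1-[3,4-bis(benzyloxy)-5-methoxyphenyl]-3-[(tert-butyldimethylsilyl)oxy]-4-iodobutoxy}prop-2-en-1-one
Conditions: NaI, NaHCO3, 2-butanone, reflux, dark
Reagents that add atoms: sodium iodide, [Na+].[I-]
Why: Finkelstein exchange (SN2 at the primary C4, driven by precipitation of NaCl) installs the weak carbon–iodine bond needed for radical generation at a stage where the C1 oxygen is already tied up in the vinylogous ester and cannot cyclise onto C4.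

Step 11
Reactants: 16 (2E)-1-[4-(benzyloxy)-3-methoxyphenyl]-3-{(1S,3S)-1-[3,4-bis(benzyloxy)-5-methoxyphenyl]-3-[(tert-butyldimethylsilyl)oxy]-4-iodobutoxy}prop-2-en-1-one
Product: 17 1-[4-(benzyloxy)-3-methoxyphenyl]-2-{(2R,4R,6S)-6-[3,4-bis(benzyloxy)-5-methoxyphenyl]-4-[(tert-butyldimethylsilyl)oxy]oxan-2-yl}ethan-1-one (all-cis oxane)
Conditions: Bu3SnH, AIBN (0.2 equiv), toluene, 85 °C, stannane added by syringe pump over 4 h (0.01 M)
Reagents that add atoms: none
Why: The tributylstannyl radical abstracts iodine from C4 to give a nucleophilic primary radical, which adds to C5, the β-carbon of the (E)-vinylogous ester O–C5=C6–C7=O, and the resulting C6 radical next to the aryl ketone takes hydrogen from Bu3SnH to carry the chain. The closest known reaction type is the stannane-mediated radical cyclisation of β-alkoxyacrylates and β-alkoxyvinyl ketones to cis-2,6-disubstituted oxanes. The oxane closes in the 6-exo-trig mode, since polar matching of the nucleophilic radical with the electron-poor C5 terminus disfavours 7-endo attack at C6. The new stereocentre C5 is set in a chair-like transition state in which the C1 aryl group, the C3 silyloxy group and the s-trans enone arm are all equatorial, so the C5 hydrogen ends up axial and cis to those at C1 and C3. The step needs ring closure to outrun direct reduction of the C4 radical and iodine abstraction to outrun stannyl attack on the enone, which the strongly activated acceptor, the weak carbon–iodine bond and slow addition of the stannane at high dilution should secure, while the neutral medium leaves the acid-labile benzylic C1–O bond, the silyl ether and the benzyl ethers untouched.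

Step 12
Reactants: 17 1-[4-(benzyloxy)-3-methoxyphenyl]-2-{(2R,4R,6S)-6-[3,4-bis(benzyloxy)-5-methoxyphenyl]-4-[(tert-butyldimethylsilyl)oxy]oxan-2-yl}ethan-1-one
Product: 18 1-[4-(benzyloxy)-3-methoxyphenyl]-2-{(2S,4R,6S)-6-[3,4-bis(benzyloxy)-5-methoxyphenyl]-4-[(tert-butyldimethylsilyl)oxy]oxan-2-yl}ethan-1-ol (both C7 epimers)
Conditions: NaBH4, MeOH/THF, 0 °C
Reagents that add atoms: none
Why: Borohydride 1,2-reduction of the aryl ketone gives the benzylic C7 carbinol as a mixture of epimers that does not matter, since C7 becomes a methylene group.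

Step 13
Reactants: 18 1-[4-(benzyloxy)-3-methoxyphenyl]-2-{(2S,4R,6S)-6-[3,4-bis(benzyloxy)-5-methoxyphenyl]-4-[(tert-butyldimethylsilyl)oxy]oxan-2-yl}ethan-1-ol
Product: 20 tert-butyl({(2S,4R,6R)-2-[3,4-bis(benzyloxy)-5-methoxyphenyl]-6-[(E)-2-[4-(benzyloxy)-3-methoxyphenyl]ethenyl]oxan-4-yl}oxy)dimethylsilane, via C7 mesylate 19 (not isolated)
Conditions: MsCl, Et3N, CH2Cl2, 0 °C; then DBU, toluene, 80 °C
Reagents that add atoms: none
Why: Sulfonylation of the electron-rich benzylic alcohol followed by base-induced β-elimination towards C6 (the only β-hydrogens) should give the conjugated (E)-styrene from both C7 epimers without acid, which would endanger the benzylic C1–O bond.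

Step 14
Reactants: 20 tert-butyl({(2S,4R,6R)-2-[3,4-bis(benzyloxy)-5-methoxyphenyl]-6-[(E)-2-[4-(benzyloxy)-3-methoxyphenyl]ethenyl]oxan-4-yl}oxy)dimethylsilane
Product: 21 (2S,4R,6R)-2-[3,4-bis(benzyloxy)-5-methoxyphenyl]-6-[(E)-2-[4-(benzyloxy)-3-methoxyphenyl]ethenyl]oxan-4-ol
Conditions: Bu4NF, THF, rt
Reagents that add atoms: none
Why: Fluoride-mediated desilylation frees the C3 hydroxyl while the phenols are still benzylated, so no air-sensitive catechol is exposed to the basic fluoride.

Step 15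
Reactants: 21 (2S,4R,6R)-2-[3,4-bis(benzyloxy)-5-methoxyphenyl]-6-[(E)-2-[4-(benzyloxy)-3-methoxyphenyl]ethenyl]oxan-4-ol
Product: 22 5-{(2S,4R,6S)-4-hydroxy-6-[2-(4-hydroxy-3-methoxyphenyl)ethyl]oxan-2-yl}-3-methoxybenzene-1,2-diol (CNP0399218.1)
Conditions: H2 (1 atm), Pd/C (10 wt% Pd), EtOAc/MeOH, rt, degassed solvents
Reagents that add atoms: none
Why: Heterogeneous hydrogenation saturates the C6=C7 styrene and hydrogenolyses the three aryl benzyl ethers in one operation, and in neutral solvent without acid the cyclic benzylic C1–O bond of the 2-aryloxane should persist, so the three stereocentres are untouched.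

**Compound list**
1 | ethyl (3S)-4-chloro-3-hydroxybutanoate | ClC[C@@H](O)CC(=O)OCC | starting material
2 | ethyl (3S)-3-[(tert-butyldimethylsilyl)oxy]-4-chlorobutanoate | ClC[C@@H](O[Si](C)(C)C(C)(C)C)CC(=O)OCC | intermediate
3 | (3S)-3-[(tert-butyldimethylsilyl)oxy]-4-chloro-N-methoxy-N-methylbutanamide | ClC[C@@H](O[Si](C)(C)C(C)(C)C)CC(=O)N(C)OC | intermediate
4 | 5-bromo-2-hydroxy-3-methoxybenzaldehyde | O=Cc1cc(Br)cc(OC)c1O | starting material
5 | 5-bromo-2-hydroxy-3-methoxyphenyl formate (not isolated) | O=COc1cc(Br)cc(OC)c1O | intermediate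
6 | 5-bromo-3-methoxybenzene-1,2-diol | Oc1cc(Br)cc(OC)c1O | intermediate
7 | 1,2-bis(benzyloxy)-5-bromo-3-methoxybenzene | COc1cc(Br)cc(OCc2ccccc2)c1OCc1ccccc1 | intermediate
8 | [3,4-bis(benzyloxy)-5-methoxyphenyl]lithium (not isolated) | [Li]c1cc(OCc2ccccc2)c(OCc2ccccc2)c(OC)c1 | intermediate
9 | lithium (3S)-1-[3,4-bis(benzyloxy)-5-methoxyphenyl]-3-[(tert-butyldimethylsilyl)oxy]-4-chloro-1-[methoxy(methyl)amino]butan-1-olate (tetrahedral adduct, C1 undefined, not isolated) | ClC[C@@H](O[Si](C)(C)C(C)(C)C)CC(O[Li])(N(C)OC)c1cc(OCc2ccccc2)c(OCc2ccccc2)c(OC)c1 | intermediate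
10 | (3S)-1-[3,4-bis(benzyloxy)-5-methoxyphenyl]-3-[(tert-butyldimethylsilyl)oxy]-4-chlorobutan-1-one | ClC[C@@H](O[Si](C)(C)C(C)(C)C)CC(=O)c1cc(OCc2ccccc2)c(OCc2ccccc2)c(OC)c1 | intermediate
11 | (1S,3S)-1-[3,4-bis(benzyloxy)-5-methoxyphenyl]-3-[(tert-butyldimethylsilyl)oxy]-4-chlorobutan-1-ol | ClC[C@@H](O[Si](C)(C)C(C)(C)C)C[C@@H](c1cc(OCc2ccccc2)c(OCc2ccccc2)c(OC)c1)O | intermediate
12 | 4-(benzyloxy)-3-methoxybenzaldehyde | O=Cc1ccc(OCc2ccccc2)c(OC)c1 | starting material
13 | 1-[4-(benzyloxy)-3-methoxyphenyl]prop-2-yn-1-ol (racemic) | C#CC(O)c1ccc(OCc2ccccc2)c(OC)c1 | intermediate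
14 | 1-[4-(benzyloxy)-3-methoxyphenyl]prop-2-yn-1-one | C#CC(=O)c1ccc(OCc2ccccc2)c(OC)c1 | intermediate
15 | (2E)-1-[4-(benzyloxy)-3-methoxyphenyl]-3-{(1S,3S)-1-[3,4-bis(benzyloxy)-5-methoxyphenyl]-3-[(tert-butyldimethylsilyl)oxy]-4-chlorobutoxy}prop-2-en-1-one | ClC[C@@H](O[Si](C)(C)C(C)(C)C)C[C@@H](c1cc(OCc2ccccc2)c(OCc2ccccc2)c(OC)c1)O/C=C/C(=O)c1ccc(OCc2ccccc2)c(OC)c1 | intermediate
16 | (2E)-1-[4-(benzyloxy)-3-methoxyphenyl]-3-{(1S,3S)-1-[3,4-bis(benzyloxy)-5-methoxyphenyl]-3-[(tert-butyldimethylsilyl)oxy]-4-iodobutoxy}prop-2-en-1-one (key-step precursor) | IC[C@@H](O[Si](C)(C)C(C)(C)C)C[C@@H](c1cc(OCc2ccccc2)c(OCc2ccccc2)c(OC)c1)O/C=C/C(=O)c1ccc(OCc2ccccc2)c(OC)c1 | intermediate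
17 | 1-[4-(benzyloxy)-3-methoxyphenyl]-2-{(2R,4R,6S)-6-[3,4-bis(benzyloxy)-5-methoxyphenyl]-4-[(tert-butyldimethylsilyl)oxy]oxan-2-yl}ethan-1-one (all-cis; key-step product) | COc1cc(C(=O)C[C@H]2C[C@@H](O[Si](C)(C)C(C)(C)C)C[C@@H](c3cc(OCc4ccccc4)c(OCc4ccccc4)c(OC)c3)O2)ccc1OCc1ccccc1 | intermediate
18 | 1-[4-(benzyloxy)-3-methoxyphenyl]-2-{(2S,4R,6S)-6-[3,4-bis(benzyloxy)-5-methoxyphenyl]-4-[(tert-butyldimethylsilyl)oxy]oxan-2-yl}ethan-1-ol (C7 epimers) | COc1cc(C(O)C[C@H]2C[C@@H](O[Si](C)(C)C(C)(C)C)C[C@@H](c3cc(OCc4ccccc4)c(OCc4ccccc4)c(OC)c3)O2)ccc1OCc1ccccc1 | intermediate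
19 | 1-[4-(benzyloxy)-3-methoxyphenyl]-2-{(2R,4R,6S)-6-[3,4-bis(benzyloxy)-5-methoxyphenyl]-4-[(tert-butyldimethylsilyl)oxy]oxan-2-yl}ethyl methanesulfonate (C7 epimers, not isolated) | COc1cc(C(OS(C)(=O)=O)C[C@H]2C[C@@H](O[Si](C)(C)C(C)(C)C)C[C@@H](c3cc(OCc4ccccc4)c(OCc4ccccc4)c(OC)c3)O2)ccc1OCc1ccccc1 | intermediate
20 | tert-butyl({(2S,4R,6R)-2-[3,4-bis(benzyloxy)-5-methoxyphenyl]-6-[(E)-2-[4-(benzyloxy)-3-methoxyphenyl]ethenyl]oxan-4-yl}oxy)dimethylsilane | COc1cc(/C=C/[C@H]2C[C@@H](O[Si](C)(C)C(C)(C)C)C[C@@H](c3cc(OCc4ccccc4)c(OCc4ccccc4)c(OC)c3)O2)ccc1OCc1ccccc1 | intermediate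
21 | (2S,4R,6R)-2-[3,4-bis(benzyloxy)-5-methoxyphenyl]-6-[(E)-2-[4-(benzyloxy)-3-methoxyphenyl]ethenyl]oxan-4-ol | COc1cc(/C=C/[C@H]2C[C@@H](O)C[C@@H](c3cc(OCc4ccccc4)c(OCc4ccccc4)c(OC)c3)O2)ccc1OCc1ccccc1 | intermediate
22 | 5-{(2S,4R,6S)-4-hydroxy-6-[2-(4-hydroxy-3-methoxyphenyl)ethyl]oxan-2-yl}-3-methoxybenzene-1,2-diol | COc1cc(CC[C@H]2C[C@@H](O)C[C@@H](c3cc(O)c(O)c(OC)c3)O2)ccc1O | target

**Step count and risk**
Total step count: 15. Longest linear sequence: 11 steps (steps 1, 2, 5, 6, 9, 10, 11, 12, 13, 14, 15); the ring A branch (steps 3, 4) joins at step 5 and the ynone branch (steps 7, 8) at step 9.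

Steps most likely to fail:

1. Step 11 (radical ring closure). The likely failure is erosion of the cis selectivity at C5 by closure through a boat-like transition state or with the enone arm axial. The fallback replaces kinetic radical control by thermodynamic, polar control. It sets out from 16: the closure is run as before and the unseparated mixture of 17 and the 2,6-trans C5 epimer F1 is treated with catalytic KOtBu in THF at 0 °C. Reversible E1cB opening of the β-alkoxy ketone to the ring-opened hydroxy enone F2 and 6-exo oxa-Michael re-closure should funnel the material into the all-equatorial isomer, returning to the route at 17.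

2. Step 10 (halide exchange). The likely failure is slow SN2 displacement at the primary chloride next to the silyloxy-bearing C3, so that prolonged heating degrades the vinylogous ester by conjugate addition of iodide or adventitious hydrolysis. The fallback uses another radical precursor, installed before the tether. It sets out from 11: displacement of chloride with PhSeNa (from (PhSe)2 and NaBH4, EtOH, rt to 60 °C), a much stronger nucleophile than iodide, should give the hydroxy selenide F3. PMe3-catalysed addition of F3 to 14, as in step 9, should give the selenide enone F4. Bu3SnH/AIBN then cleaves the carbon–selenium bond to the same C4 radical, and the route is rejoined at 17.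

3. Step 9 (oxa-Michael addition). The likely failure is phosphine-triggered oligomerisation of the terminal aryl ynone outrunning addition of the hindered secondary benzylic alcohol. The fallback uses an acrylate tether and brings in ring B after ring closure. It sets out from 11: N-methylmorpholine-catalysed addition to methyl propiolate in CH2Cl2 should give the β-alkoxyacrylate chloride F5. NaI in refluxing 2-butanone should give the β-alkoxyacrylate iodide F6, the acrylate tolerating long heating. Bu3SnH/AIBN should close the oxane in the same 6-exo chair mode to the oxane ester F7, and iBu2AlH at −78 °C should give the oxane aldehyde F8. Addition of [4-(benzyloxy)-3-methoxyphenyl]magnesium bromide F9 (from commercial 1-(benzyloxy)-4-bromo-2-methoxybenzene and Mg in THF) at −78 °C should give the C7 carbinol, rejoining the route at 18.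

**Further compounds**
F1 | step 11 | 1-[4-(benzyloxy)-3-methoxyphenyl]-2-{(2S,4R,6S)-6-[3,4-bis(benzyloxy)-5-methoxyphenyl]-4-[(tert-butyldimethylsilyl)oxy]oxan-2-yl}ethan-1-one (2,6-trans C5 epimer of 17) | COc1cc(C(=O)C[C@@H]2C[C@@H](O[Si](C)(C)C(C)(C)C)C[C@@H](c3cc(OCc4ccccc4)c(OCc4ccccc4)c(OC)c3)O2)ccc1OCc1ccccc1
F2 | step 11 | (2E,5R,7S)-1-[4-(benzyloxy)-3-methoxyphenyl]-7-[3,4-bis(benzyloxy)-5-methoxyphenyl]-5-[(tert-butyldimethylsilyl)oxy]-7-hydroxyhept-2-en-1-one | O=C(/C=C/C[C@@H](O[Si](C)(C)C(C)(C)C)C[C@@H](c1cc(OCc2ccccc2)c(OCc2ccccc2)c(OC)c1)O)c1ccc(OCc2ccccc2)c(OC)c1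
F3 | step 10 | (1S,3S)-1-[3,4-bis(benzyloxy)-5-methoxyphenyl]-3-[(tert-butyldimethylsilyl)oxy]-4-(phenylselanyl)butan-1-ol | c1ccccc1[Se]C[C@@H](O[Si](C)(C)C(C)(C)C)C[C@@H](c1cc(OCc2ccccc2)c(OCc2ccccc2)c(OC)c1)O
F4 | step 10 | (2E)-1-[4-(benzyloxy)-3-methoxyphenyl]-3-{(1S,3S)-1-[3,4-bis(benzyloxy)-5-methoxyphenyl]-3-[(tert-butyldimethylsilyl)oxy]-4-(phenylselanyl)butoxy}prop-2-en-1-one | c1ccccc1[Se]C[C@@H](O[Si](C)(C)C(C)(C)C)C[C@@H](c1cc(OCc2ccccc2)c(OCc2ccccc2)c(OC)c1)O/C=C/C(=O)c1ccc(OCc2ccccc2)c(OC)c1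
F5 | step 9 | methyl (2E)-3-{(1S,3S)-1-[3,4-bis(benzyloxy)-5-methoxyphenyl]-3-[(tert-butyldimethylsilyl)oxy]-4-chlorobutoxy}prop-2-enoate | ClC[C@@H](O[Si](C)(C)C(C)(C)C)C[C@@H](c1cc(OCc2ccccc2)c(OCc2ccccc2)c(OC)c1)O/C=C/C(=O)OC
F6 | step 9 | methyl (2E)-3-{(1S,3S)-1-[3,4-bis(benzyloxy)-5-methoxyphenyl]-3-[(tert-butyldimethylsilyl)oxy]-4-iodobutoxy}prop-2-enoate | IC[C@@H](O[Si](C)(C)C(C)(C)C)C[C@@H](c1cc(OCc2ccccc2)c(OCc2ccccc2)c(OC)c1)O/C=C/C(=O)OC
F7 | step 9 | methyl 2-{(2R,4R,6S)-6-[3,4-bis(benzyloxy)-5-methoxyphenyl]-4-[(tert-butyldimethylsilyl)oxy]oxan-2-yl}acetate | COC(=O)C[C@H]1C[C@@H](O[Si](C)(C)C(C)(C)C)C[C@@H](c2cc(OCc3ccccc3)c(OCc3ccccc3)c(OC)c2)O1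
F8 | step 9 | 2-{(2R,4R,6S)-6-[3,4-bis(benzyloxy)-5-methoxyphenyl]-4-[(tert-butyldimethylsilyl)oxy]oxan-2-yl}acetaldehyde | O=CC[C@H]1C[C@@H](O[Si](C)(C)C(C)(C)C)C[C@@H](c2cc(OCc3ccccc3)c(OCc3ccccc3)c(OC)c2)O1
F9 | step 9 | [4-(benzyloxy)-3-methoxyphenyl]magnesium bromide | Br[Mg]c1ccc(OCc2ccccc2)c(OC)c1
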